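**Retrosynthetic overview**

1. The target 16 comes from its chromene 5‑O‑TBS ether 15 by desilylation. 15 is disconnected at the C3–O bond of ring A to the 4‑aryl‑3,5‑diprenylphenol 13.
2. The strategy rests on this feature: without O3, ring A (C1 bears the chromene, C2 and C6 the prenyls, C4 the hydroxyl) has a local mirror plane through C1 and C4. C3 and C5 are therefore equivalent, and ortho‑oxygenation of the C4 phenol can only give the 3,4‑catechol.
3. 13 is disconnected at the biaryl bond C1(ring A)–C7(chromene): 1,2‑addition of chromenyllithium 10 to the quinone monoketal 5, then ketal hydrolysis and zinc reduction of the p‑quinol.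
4. 5 comes from 4‑methoxyphenol by two successive ortho‑prenylations and oxidation in methanol. 9 comes from 5‑bromoresorcinol and 3‑methylbut‑2‑enal, then silylation.
5. Ring order: the pyran ring of the chromene is the only ring built (step 4). Both benzene rings are bought; ring A is dearomatised in step 3 and rearomatised in step 7.

Key step: step 8

Remark: the target has no stereocentre, and with two ortho hydrogens on the chromene side of the biaryl bond it has no stable chiral axis. It is one achiral compound, so no step needs stereocontrol.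

**Route**

Step 1
Reactants: 1 4‑methoxyphenol; 2 prenyl bromide (1‑bromo‑3‑methylbut‑2‑ene)
Product: 3 4‑methoxy‑2‑(3‑methylbut‑2‑en‑1‑yl)phenol
Conditions: NaH (1.1 equiv), toluene, 0 °C; 2 (1.0 equiv), 0 °C → rt
Reagents that add atoms: none
Why: ortho‑C‑alkylation of a sodium phenoxide in a non‑polar solvent, where the tight ion pair steers the allylic bromide to the ring carbon next to oxygen; the para position is blocked by methoxy, and one equivalent of bromide should hold the reaction at the mono‑prenyl stage.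

Step 2
Reactants: 3 4‑methoxy‑2‑(3‑methylbut‑2‑en‑1‑yl)phenol; 2 prenyl bromide (1‑bromo‑3‑methylbut‑2‑ene)
Product: 4 4‑methoxy‑2,6‑bis(3‑methylbut‑2‑en‑1‑yl)phenol
Conditions: NaH (1.1 equiv), toluene, 0 °C; 2 (1.1 equiv), 0 °C → rt
Reagents that add atoms: none
Why: a second ortho‑C‑alkylation of the sodium phenoxide under the same non‑polar conditions, now directed to the only free ortho carbon; working from isolated 3 lets base and bromide be set for this alkylation alone and lets O‑alkylated material from step 1 be removed first.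

Step 3
Reactants: 4 4‑methoxy‑2,6‑bis(3‑methylbut‑2‑en‑1‑yl)phenol
Product: 5 4,4‑dimethoxy‑2,6‑bis(3‑methylbut‑2‑en‑1‑yl)cyclohexa‑2,5‑dien‑1‑one
Conditions: PhI(OAc)2, MeOH, 0 °C
Reagents that add atoms: methanol, CO
Why: iodine(III) oxidative dearomatisation of a 4‑methoxyphenol to the p‑quinone monoketal, with methanol captured at the methoxy‑bearing para carbon; the isolated trisubstituted alkenes should not react at 0 °C.

Step 4
Reactants: 6 5‑bromoresorcinol; 7 3‑methylbut‑2‑enal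
Product: 8 7‑bromo‑2,2‑dimethyl‑2H‑chromen‑5‑ol
Conditions: ethylenediamine diacetate (20 mol%), toluene, reflux; 7 (1.05 equiv)
Reagents that add atoms: none
Why: amine‑catalysed Knoevenagel‑type condensation of the enal at resorcinol C2 (the carbon between the two hydroxyls, as in cannabichromene‑type chromenylations), then dehydration to an o‑quinone methide and oxa‑6π electrocyclisation onto either of the two equivalent hydroxyls, which should give the 5‑hydroxy‑7‑bromo isomer; one equivalent of enal limits a second annulation.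

Step 5
Reactants: 8 7‑bromo‑2,2‑dimethyl‑2H‑chromen‑5‑ol
Product: 9 tert‑butyl[(7‑bromo‑2,2‑dimethyl‑2H‑chromen‑5‑yl)oxy]dimethylsilane
Conditions: TBSCl, imidazole, DMF, rt
Reagents that add atoms: tert‑butyldimethylsilyl chloride, CC(C)(C)[Si](C)(C)Cl
Why: standard imidazole‑promoted silylation of a phenol, which masks the only hydroxyl that would otherwise compete in the later oxygenation.

Step 6
Reactants: 9 tert‑butyl[(7‑bromo‑2,2‑dimethyl‑2H‑chromen‑5‑yl)oxy]dimethylsilane; 5 4,4‑dimethoxy‑2,6‑bis(3‑methylbut‑2‑en‑1‑yl)cyclohexa‑2,5‑dien‑1‑one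
Product: 11 1‑[5‑(tert‑butyldimethylsilyloxy)‑2,2‑dimethyl‑2H‑chromen‑7‑yl]‑4,4‑dimethoxy‑2,6‑bis(3‑methylbut‑2‑en‑1‑yl)cyclohexa‑2,5‑dien‑1‑ol, via [5‑(tert‑butyldimethylsilyloxy)‑2,2‑dimethyl‑2H‑chromen‑7‑yl]lithium 10 (not isolated)
Conditions: n‑BuLi, THF, −78 °C; then 5, −78 → −40 °C; H2O quench
Reagents that add atoms: none
Why: bromine–lithium exchange gives an aryllithium with two ortho hydrogens and the silyloxy group meta to lithium (no silyl migration), which should add 1,2 to the only carbonyl of the quinone monoketal (aryllithium addition to a quinone monoketal), the ketal blocking the other quinone carbon.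

Step 7
Reactants: 11 1‑[5‑(tert‑butyldimethylsilyloxy)‑2,2‑dimethyl‑2H‑chromen‑7‑yl]‑4,4‑dimethoxy‑2,6‑bis(3‑methylbut‑2‑en‑1‑yl)cyclohexa‑2,5‑dien‑1‑ol
Product: 13 4‑[5‑(tert‑butyldimethylsilyloxy)‑2,2‑dimethyl‑2H‑chromen‑7‑yl]‑3,5‑bis(3‑methylbut‑2‑en‑1‑yl)phenol, via 4‑[5‑(tert‑butyldimethylsilyloxy)‑2,2‑dimethyl‑2H‑chromen‑7‑yl]‑4‑hydroxy‑3,5‑bis(3‑methylbut‑2‑en‑1‑yl)cyclohexa‑2,5‑dien‑1‑one 12 (not isolated)
Conditions: AcOH/THF/H2O, rt, until the ketal is consumed; then Zn dust, rt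
Reagents that add atoms: water, O
Why: mild acid hydrolysis of the quinol ketal gives the p‑quinol, and zinc in acetic acid then removes the tertiary hydroxyl by electron transfer to the dienone with aromatisation (reductive aromatisation of a p‑quinol to a phenol); zinc is added only after hydrolysis so that the methyl ether cannot form, and the aryl silyl ether, prenyl groups and chromene should tolerate aqueous acetic acid at room temperature.

Step 8
Reactants: 13 4‑[5‑(tert‑butyldimethylsilyloxy)‑2,2‑dimethyl‑2H‑chromen‑7‑yl]‑3,5‑bis(3‑methylbut‑2‑en‑1‑yl)phenol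
Product: 15 4‑[5‑(tert‑butyldimethylsilyloxy)‑2,2‑dimethyl‑2H‑chromen‑7‑yl]‑3,5‑bis(3‑methylbut‑2‑en‑1‑yl)benzene‑1,2‑diol, via 4‑[5‑(tert‑butyldimethylsilyloxy)‑2,2‑dimethyl‑2H‑chromen‑7‑yl]‑3,5‑bis(3‑methylbut‑2‑en‑1‑yl)cyclohexa‑3,5‑diene‑1,2‑dione 14 (not isolated)
Conditions: IBX (1.1 equiv), DMF, 0 °C → rt, argon, dark; then aq. Na2S2O4, rt
Reagents that add atoms: 2‑iodoxybenzoic acid (IBX), O=C1OI(=O)(O)c2ccccc12
Why: The free C4 phenol of ring A exchanges onto iodine(V), and the aryloxy‑λ5‑iodane delivers an iodine‑bound oxygen intramolecularly to the ortho carbon C3; the iodine(III) catecholate then collapses to the o‑quinone 14 and 2‑iodobenzoic acid, and dithionite added to the same flask reduces 14 to the catechol 15 (closest known reaction: IBX ortho‑oxygenation of phenols to o‑quinones with reductive work‑up to catechols). No ring is closed and no stereocentre is formed. The step needs site selectivity and chemoselectivity: the para carbon C1 is blocked by ring B, C3 and C5 are interchanged by the local mirror plane through C1 and C4 so that either gives the same 3,4‑catechol, and the only other phenol is silylated. The prenyl and chromene alkenes should not be oxidised by IBX at room temperature, and immediate reduction keeps the prenyl‑substituted o‑quinone from tautomerising to an o‑quinone methide that would close onto the C2 prenyl group.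

Step 9
Reactants: 15 4‑[5‑(tert‑butyldimethylsilyloxy)‑2,2‑dimethyl‑2H‑chromen‑7‑yl]‑3,5‑bis(3‑methylbut‑2‑en‑1‑yl)benzene‑1,2‑diol
Product: 16 clusiachromene D, 4‑(5‑hydroxy‑2,2‑dimethyl‑2H‑chromen‑7‑yl)‑3,5‑bis(3‑methylbut‑2‑en‑1‑yl)benzene‑1,2‑diol
Conditions: TBAF, AcOH (1:1), degassed THF, 0 °C, argon
Reagents that add atoms: none
Why: fluoride cleavage of an aryl silyl ether, buffered with acetic acid and run without oxygen so that the electron‑rich catechol is not exposed to basic phenoxide conditions that would favour air oxidation.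

**Compound list**

1 | 4‑methoxyphenol | COc1ccc(O)cc1 | starting material
2 | prenyl bromide (1‑bromo‑3‑methylbut‑2‑ene) | CC(C)=CCBr | starting material
3 | 4‑methoxy‑2‑(3‑methylbut‑2‑en‑1‑yl)phenol | COc1ccc(O)c(CC=C(C)C)c1 | intermediate
4 | 4‑methoxy‑2,6‑bis(3‑methylbut‑2‑en‑1‑yl)phenol | COc1cc(CC=C(C)C)c(O)c(CC=C(C)C)c1 | intermediate
5 | 4,4‑dimethoxy‑2,6‑bis(3‑methylbut‑2‑en‑1‑yl)cyclohexa‑2,5‑dien‑1‑one | COC1(OC)C=C(CC=C(C)C)C(=O)C(CC=C(C)C)=C1 | intermediate
6 | 5‑bromoresorcinol (5‑bromobenzene‑1,3‑diol) | Oc1cc(O)cc(Br)c1 | starting material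
7 | 3‑methylbut‑2‑enal | CC(C)=CC=O | starting material
8 | 7‑bromo‑2,2‑dimethyl‑2H‑chromen‑5‑ol | CC1(C)C=Cc2c(O)cc(Br)cc2O1 | intermediate
9 | tert‑butyl[(7‑bromo‑2,2‑dimethyl‑2H‑chromen‑5‑yl)oxy]dimethylsilane | CC1(C)C=Cc2c(O[Si](C)(C)C(C)(C)C)cc(Br)cc2O1 | intermediate
10 | [5‑(tert‑butyldimethylsilyloxy)‑2,2‑dimethyl‑2H‑chromen‑7‑yl]lithium | [Li]c1cc(O[Si](C)(C)C(C)(C)C)c2C=CC(C)(C)Oc2c1 | intermediate (not isolated)
11 | 1‑[5‑(tert‑butyldimethylsilyloxy)‑2,2‑dimethyl‑2H‑chromen‑7‑yl]‑4,4‑dimethoxy‑2,6‑bis(3‑methylbut‑2‑en‑1‑yl)cyclohexa‑2,5‑dien‑1‑ol | COC1(OC)C=C(CC=C(C)C)C(O)(c2cc(O[Si](C)(C)C(C)(C)C)c3C=CC(C)(C)Oc3c2)C(CC=C(C)C)=C1 | intermediate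
12 | 4‑[5‑(tert‑butyldimethylsilyloxy)‑2,2‑dimethyl‑2H‑chromen‑7‑yl]‑4‑hydroxy‑3,5‑bis(3‑methylbut‑2‑en‑1‑yl)cyclohexa‑2,5‑dien‑1‑one | O=C1C=C(CC=C(C)C)C(O)(c2cc(O[Si](C)(C)C(C)(C)C)c3C=CC(C)(C)Oc3c2)C(CC=C(C)C)=C1 | intermediate (not isolated)
13 | 4‑[5‑(tert‑butyldimethylsilyloxy)‑2,2‑dimethyl‑2H‑chromen‑7‑yl]‑3,5‑bis(3‑methylbut‑2‑en‑1‑yl)phenol | CC(C)=CCc1cc(O)cc(CC=C(C)C)c1-c1cc(O[Si](C)(C)C(C)(C)C)c2C=CC(C)(C)Oc2c1 | intermediate
14 | 4‑[5‑(tert‑butyldimethylsilyloxy)‑2,2‑dimethyl‑2H‑chromen‑7‑yl]‑3,5‑bis(3‑methylbut‑2‑en‑1‑yl)cyclohexa‑3,5‑diene‑1,2‑dione | CC(C)=CCC1=CC(=O)C(=O)C(CC=C(C)C)=C1c1cc(O[Si](C)(C)C(C)(C)C)c2C=CC(C)(C)Oc2c1 | intermediate (not isolated)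
15 | 4‑[5‑(tert‑butyldimethylsilyloxy)‑2,2‑dimethyl‑2H‑chromen‑7‑yl]‑3,5‑bis(3‑methylbut‑2‑en‑1‑yl)benzene‑1,2‑diol | CC(C)=CCc1cc(O)c(O)c(CC=C(C)C)c1-c1cc(O[Si](C)(C)C(C)(C)C)c2C=CC(C)(C)Oc2c1 | intermediate
16 | clusiachromene D, 4‑(5‑hydroxy‑2,2‑dimethyl‑2H‑chromen‑7‑yl)‑3,5‑bis(3‑methylbut‑2‑en‑1‑yl)benzene‑1,2‑diol | CC(C)=CCc1cc(O)c(O)c(CC=C(C)C)c1-c1cc(O)c2c(c1)OC(C)(C)C=C2 | target

**Step count**

Total steps: 9. Longest linear sequence: 7 steps (steps 1, 2, 3, 6, 7, 8, 9 from 4‑methoxyphenol). The branch from 5‑bromoresorcinol (steps 4, 5, 6, 7, 8, 9) has 6 steps.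

**Steps most likely to fail**

Step 8. Oxygen transfer to an ortho carbon flanked by a prenyl group may be slow. The o‑quinone may also tautomerise and cyclise onto the neighbouring prenyl group, or be oxidised further, before the reductant reaches it. The fallback sets out from 13 and avoids both iodine(V) and the o‑quinone. Magnesium‑mediated ortho‑formylation (MgCl2, Et3N, paraformaldehyde, MeCN, reflux) should place a formyl group on C3, either ortho carbon again giving the same compound. This gives 3‑[5‑(tert‑butyldimethylsilyloxy)‑2,2‑dimethyl‑2H‑chromen‑7‑yl]‑6‑hydroxy‑2,4‑bis(3‑methylbut‑2‑en‑1‑yl)benzaldehyde F1. Dakin oxidation (30% H2O2, one equivalent of NaOH, THF/H2O, 0 °C, argon) should then convert the salicylaldehyde through its aryl formate into catechol 15, where the fallback comes back to the route. Hydroperoxide is a nucleophilic oxidant and should leave the prenyl and chromene alkenes alone, and one equivalent of base should form only the salicylaldehyde phenoxide and spare the silyl ether.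

Step 6. Addition to a carbonyl flanked by two prenyl groups may be slow, so that electron transfer to the dienone or proton abstraction from the doubly allylic methylenes competes. The fallback sets out from 5 and 9 and replaces carbonyl addition by a cross‑coupling. Hydrolysis of 5 (aqueous oxalic acid, THF) should give 2,6‑bis(3‑methylbut‑2‑en‑1‑yl)cyclohexa‑2,5‑diene‑1,4‑dione F2, and dithionite reduction of F2 should give 2,6‑bis(3‑methylbut‑2‑en‑1‑yl)benzene‑1,4‑diol F3. Pivaloyl chloride in pyridine at 0 °C should acylate only the hydroxyl that has no ortho substituents, giving 4‑hydroxy‑3,5‑bis(3‑methylbut‑2‑en‑1‑yl)phenyl 2,2‑dimethylpropanoate F4. Tf2O and pyridine should then convert the remaining hindered hydroxyl of F4 into the triflate, 2,6‑bis(3‑methylbut‑2‑en‑1‑yl)‑4‑(2,2‑dimethylpropanoyloxy)phenyl trifluoromethanesulfonate F5. From 9, n‑BuLi and then ZnCl2 should give [5‑(tert‑butyldimethylsilyloxy)‑2,2‑dimethyl‑2H‑chromen‑7‑yl]zinc chloride F6. Base‑free Negishi coupling of F5 with F6 (Pd(OAc)2, RuPhos, THF, 60 °C) should give 4‑[5‑(tert‑butyldimethylsilyloxy)‑2,2‑dimethyl‑2H‑chromen‑7‑yl]‑3,5‑bis(3‑methylbut‑2‑en‑1‑yl)phenyl 2,2‑dimethylpropanoate F7. DIBAL‑H at −78 °C should remove the pivalate without touching the aryl silyl ether and give 13, where the fallback comes back to the route.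

Step 1. O‑alkylation, double alkylation at one ortho carbon to a dearomatised dienone, and acid‑promoted closure of the ortho‑prenylphenol to a chroman may all lower the yield of ortho‑C‑prenylation, and the same losses can recur in step 2. The fallback sets out from 1, builds the two side chains by sigmatropic rearrangement and metathesis, and replaces steps 1 and 2 together. Allyl bromide and K2CO3 in acetone should give 1‑methoxy‑4‑(prop‑2‑en‑1‑yloxy)benzene F8, and Claisen rearrangement (N,N‑diethylaniline, 190 °C) should give 4‑methoxy‑2‑(prop‑2‑en‑1‑yl)phenol F9. A second O‑allylation should give 1‑methoxy‑3‑(prop‑2‑en‑1‑yl)‑4‑(prop‑2‑en‑1‑yloxy)benzene F10, and a second Claisen rearrangement to the remaining ortho carbon should give 4‑methoxy‑2,6‑di(prop‑2‑en‑1‑yl)phenol F11. Double cross‑metathesis of F11 with 2‑methylbut‑2‑ene (Grubbs second‑generation catalyst, CH2Cl2, 40 °C) should give 4, where the fallback comes back to the route.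

**Further compounds**

F1 | step 8 | 3‑[5‑(tert‑butyldimethylsilyloxy)‑2,2‑dimethyl‑2H‑chromen‑7‑yl]‑6‑hydroxy‑2,4‑bis(3‑methylbut‑2‑en‑1‑yl)benzaldehyde | CC(C)=CCc1cc(O)c(C=O)c(CC=C(C)C)c1-c1cc(O[Si](C)(C)C(C)(C)C)c2C=CC(C)(C)Oc2c1
F2 | step 6 | 2,6‑bis(3‑methylbut‑2‑en‑1‑yl)cyclohexa‑2,5‑diene‑1,4‑dione | O=C1C=C(CC=C(C)C)C(=O)C(CC=C(C)C)=C1
F3 | step 6 | 2,6‑bis(3‑methylbut‑2‑en‑1‑yl)benzene‑1,4‑diol | Oc1cc(CC=C(C)C)c(O)c(CC=C(C)C)c1
F4 | step 6 | 4‑hydroxy‑3,5‑bis(3‑methylbut‑2‑en‑1‑yl)phenyl 2,2‑dimethylpropanoate | CC(C)(C)C(=O)Oc1cc(CC=C(C)C)c(O)c(CC=C(C)C)c1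
F5 | step 6 | 2,6‑bis(3‑methylbut‑2‑en‑1‑yl)‑4‑(2,2‑dimethylpropanoyloxy)phenyl trifluoromethanesulfonate | CC(C)(C)C(=O)Oc1cc(CC=C(C)C)c(OS(=O)(=O)C(F)(F)F)c(CC=C(C)C)c1
F6 | step 6 | [5‑(tert‑butyldimethylsilyloxy)‑2,2‑dimethyl‑2H‑chromen‑7‑yl]zinc chloride | Cl[Zn]c1cc(O[Si](C)(C)C(C)(C)C)c2C=CC(C)(C)Oc2c1
F7 | step 6 | 4‑[5‑(tert‑butyldimethylsilyloxy)‑2,2‑dimethyl‑2H‑chromen‑7‑yl]‑3,5‑bis(3‑methylbut‑2‑en‑1‑yl)phenyl 2,2‑dimethylpropanoate | CC(C)=CCc1cc(OC(=O)C(C)(C)C)cc(CC=C(C)C)c1-c1cc(O[Si](C)(C)C(C)(C)C)c2C=CC(C)(C)Oc2c1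
F8 | step 1 | 1‑methoxy‑4‑(prop‑2‑en‑1‑yloxy)benzene | COc1ccc(OCC=C)cc1
F9 | step 1 | 4‑methoxy‑2‑(prop‑2‑en‑1‑yl)phenol | COc1ccc(O)c(CC=C)c1
F10 | step 1 | 1‑methoxy‑3‑(prop‑2‑en‑1‑yl)‑4‑(prop‑2‑en‑1‑yloxy)benzene | COc1ccc(OCC=C)c(CC=C)c1
F11 | step 1 | 4‑methoxy‑2,6‑di(prop‑2‑en‑1‑yl)phenol | COc1cc(CC=C)c(O)c(CC=C)c1
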